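The vessel was closed, stirred and isothermal, and I charged the free catalyst as 0.35 mol% of the substrate, so percent of product divided by that loading counted turnovers per catalyst.

common to all: free catalyst 0.35 mol%
- midnight: substrate 0.0029 M; reagent 1.8 equiv; run made earlier
- dusk: substrate 0.0055 M; reagent 1.8 equiv; run made earlier
- noon: substrate 0.011 M; reagent 1.8 equiv; run made earlier
- north-east: substrate 0.0025 M; reagent 1.80 equiv; time 1.0 h
- east: substrate 0.0050 M; reagent 1.80 equiv; time 1.0 h
- south-west: substrate 0.010 M; reagent 1.80 equiv; time 1.0 h

| run | time / min | product / % |
|---|---|---|
| midnight | 4.00 | 3.9 |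
| midnight | 10.0 | 8.3 |
| midnight | 20.0 | 14.2 |
| midnight | 30.0 | 20.5 |
| midnight | 40.0 | 24.8 |
| dusk | 3.00 | 4.4 |
| dusk | 6.00 | 8.0 |
| dusk | 12.0 | 13.1 |
| dusk | 20.0 | 19.4 |
| dusk | 40.0 | 30.1 |
| noon | 4.00 | 4.1 |
| noon | 10.0 | 7.8 |
| noon | 20.0 | 13.3 |
| noon | 30.0 | 16.1 |
| noon | 40.0 | 19.4 |

(readings scatter by 0.5 percentage points)

- "hardly changes" means that all values lie within two and a half points (for a concentration: within two and a half percent of the largest)

- amount of product at the end, in percent of the substrate charged for north-east, east, south-west, in this order
- the course of these numbers from the first flask to the last (falls all the way / hardly changes / rises all the way / falls, then rises / rises, then falls)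

How fast did a catalyst work at the start? From the first reading of each run I read a turnover frequency of 2.79 min⁻¹ in the midnight run, 4.19 min⁻¹ in the dusk run and 2.93 min⁻¹ in the noon run, so the dusk run began faster than either neighbour.

Did that order last? I took the late turnover frequency, f, 1.53 min⁻¹ in the dusk run, which is the product gained per minute between the readings at 20.0 min and 40.0 min, divided by the loading. Over the same stretch f read 1.51 min⁻¹ in the midnight run and 0.871 min⁻¹ in the noon run. The lead of the dusk run over the midnight run in these readings had therefore shrunk, while the noon run had fallen behind the midnight run.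

What did that give at 1.0 h? Holding f for the last stretch, I reckoned 35.4% for the midnight run, 40.8% for the dusk run and 25.5% for the noon run. The dusk figure stood higher than the midnight figure and the noon figure, so I expected the new row, at slightly lower concentrations, to rise and then fall. In the dusk run f was lower than the starting frequency, so the pace had dropped, and I held my midnight and dusk figures to be high.

The forecast gave 28%, 35% and 24.5%, with the course rises, then falls, on the ground that “activity rises with concentration at first, then drops”. Its values for the north-east and east flasks lay below my figures for the midnight and dusk runs.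

The flasks gave 29.4%, 38.1% and 26.5%, and the course was rises, then falls, as forecast.

    substrate + free catalyst ⇌ catalyst intermediate A (K = 160 L mol⁻¹, k = 7300 L mol⁻¹ min⁻¹)
    catalyst intermediate B ⇌ by-product + catalyst intermediate C (K = 0.00450 M, k = 1800 min⁻¹)
    substrate + catalyst intermediate B ⇌ idle complex, settled at all times (K = 8200 L mol⁻¹)
    reagent + catalyst intermediate A ⇌ catalyst intermediate B (K = 19.0 L mol⁻¹, k = 2400 L mol⁻¹ min⁻¹)
    catalyst intermediate C → free catalyst + product (k = 33.0 min⁻¹)

At 1.00 h the idle complex held 37.3% of the catalyst charged in the east flask and 82.4% in the south-west flask. Reckoned from 0.500 h to 1.0 h, f was 1.29 min⁻¹ in the east flask, lower than the 1.53 min⁻¹ read between 20.0 min and 40.0 min in the dusk run. From 0.500 h to 1.0 h, f in the south-west flask was 0.849 min⁻¹, against 0.871 min⁻¹ read between 20.0 min and 40.0 min in the noon run.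

(The data were computed for an exercise, noise included.)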